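## Structural features

The target is a sesquineolignan in which a tetralin (C1–C4, C4a, C5–C8, C8a; ring C is the fused arene with OH at C7 and OMe at C6) carries ring B at C1, methyl groups at C2 and C3 and a bare methylene at C4. Ring B (4-oxy-3-methoxyphenyl) is linked through its para oxygen to C8' of a 1-arylpropane-1,2-diol unit whose C7' bears a free hydroxyl and ring A (4-hydroxy-3-methoxyphenyl), with C9' as the methyl group. There are five stereocentres in two separate groups: C1, C2 and C3 are contiguous and all-trans (1S,2S,3R), and C7'/C8' are contiguous and erythro (7'S,8'R). Ring B insulates the two groups from each other, so each must be set in absolute terms. The fragile sites are the para-hydroxybenzylic alcohol at C7' (ionisation to a quinone methide or benzylic cation under acid or strong base), the three oxidisable phenols and the doubly benzylic C1–H. The real difficulty is the C2/C3 pair, two adjacent methyl-bearing carbons with no heteroatom to direct stereocontrol, together with telling three almost identical guaiacyl phenols apart and forming the aryl ether at the secondary carbon C8' with defined configuration. The key step exploits the chain ring C–C4H2–C3H(CH3)–C2H(CH3): a benzyl group followed by two ethylidene units, each of which is exactly the carbon delivered by a lithiated ethyl ester carbenoid, so both C–C bonds and both stereocentres arise from two successive boron-to-carbon migrations. C8a lies para to the C6 methoxy group and is therefore the innately nucleophilic position of ring C, which lets C1–C8a be closed later without a halogen handle.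

## Logic of the disconnections

34 ⇒ 33 ⇒ 32. The ring C benzyl C–O bond and the two O–Si bonds (ring A and C7') are cut first. The free phenols and the C7' carbinol are thereby masked until the end. The forward steps must be buffered fluoride and neutral hydrogenolysis, so that the C7' benzylic alcohol and C1–H are not touched.

32 ⇒ 23 + 31. The C8'–O(ring B) bond is cut. This is the most convergent cut: it separates the three tetralin stereocentres from the two side-chain stereocentres at a heteroatom bond. The forward step is an SN2 etherification with inversion at C8', so 31 must be threo (1S,2S), its C7' oxygen must be blocked, and the ring B hydroxyl must be the only acidic OH in 23.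

31 ⇒ 30 ⇒ 29 ⇒ 27 + 28 (28 from 25, from 24; 27 from 26). The C7'–C(ring A) bond is cut. C8' then comes from the chiral pool, and the two oxygens are differentiated by construction (one arrives protected, the other is born free), so no regioselective protection of a diol is needed. The forward addition must be chelation-controlled (syn) and 27 must not racemise.

23 ⇒ 22 ⇒ 21. The C1–C8a bond is cut. C8a is para to the C6 methoxy group and a cation at C1 is stabilised by the para oxygen of ring B, so an intramolecular electrophilic substitution can close the ring. The gain is an acyclic chain whose only fixed stereocentres are C2 and C3; the configuration at C1 in 21 is irrelevant. The demand is that the cyclisation prefers the transition state with all three substituents pseudo-equatorial and the position para to the methoxy group, and that the protecting groups tolerate acid.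

21 ⇒ 14 + 17 (through 18, 19, 20). The C1–C2 bond is cut. The C2–B bond of 14 is the handle; 17 supplies ring B together with C1 as a benzylic carbenoid equivalent, and oxidation of the new C–B bond gives the hydroxyl needed for ionisation. The forward step must transfer C2 with retention; it needs no control at C1.

17 ⇒ 16 ⇒ 15 ⇒ 1. The carbamate C–O bond, a C–H bond and an O–Si bond are cut. These are routine operations on the same starting material as ring C; the silyl ether is chosen to be orthogonal to the ring C benzyl ether.

14 ⇒ 6 + 8 + 8 (through 9–13). The C3–C2 and then the C4–C3 bonds are cut. Both stereocentres come from one achiral ester and the two enantiomers of a diamine, and the precursor 6 is achiral. The forward step needs exactly one insertion per stage and complete stereospecificity. For that reason 6 carries no halogen or other group that could react with an organolithium reagent.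

6 ⇒ 4 + 5, 4 ⇒ 3 ⇒ 2 ⇒ 1, and 8 ⇒ 7. The benzylic C–B bond, the C–Cl bond, a C–H bond, the benzyl ether and the ester C–O bond are cut. This reduces everything to three commodity chemicals; the borylation must be selective for the benzylic chloride.

## Other disconnections considered

Alternative 1: The cut runs through C3–C4 and C4–C4a, so that C4 is supplied by formaldehyde A3 and the ring closes onto ring C. In the forward direction the acyclic aldehyde A2 (C1 and C2 already in place, C3 a methylene next to the formyl group) would undergo an amine/carboxylic acid-mediated Mannich condensation–elimination with A3 to the α-methylene aldehyde. Strong acid would then let the free ring C phenol add through C4a (para to the C7 hydroxyl) to C4 in an intramolecular conjugate Friedel–Crafts alkylation, and protonation at C3 would give A1.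
- In its favour: one pot, a one-carbon feedstock for C4, no protecting group on the ring C phenol (it even drives the closure), and a C3 centre that can equilibrate to the all-trans arrangement because it is α to the aldehyde.
- Against it here: the C1/C2 diad of A2, a diarylmethine with two electronically similar aryl groups, has to be made enantioselectively beforehand. The arene must choose C4a over C8. The formyl group of A1 must then be taken down to a methyl group in the presence of a phenol and an aryl ester.
- Comparison: both plans form two skeletal bonds in the key step, but alternative 1 also closes the carbocycle, and on that point it is the better plan. It is the equal of the chosen plan in using the innate nucleophilicity of ring C. Mechanistically its C3 rests on thermodynamic control and its C1/C2 on an earlier asymmetric step, whereas the chosen plan fixes C2 and C3 by stereospecific reagent-controlled migrations. In step economy the chosen plan delivers both methyl groups at the right oxidation level, while alternative 1 spends several steps after its key step on CHO to CH3.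

Alternative 2: The cut removes C1–C2 and C3–C4 together, dividing the carbocycle into an ortho-quinodimethane (ring C with C1 and C4) and a two-carbon dienophile (C2, C3). Irradiation of the ortho-methyl diaryl ketone A5 near 350 nm would give, by photoenolisation, a hydroxy-ortho-quinodimethane that is trapped by dimethyl fumarate A6 on a chiral titanium diolate template in a Diels–Alder reaction to give A4.
- In its favour: the largest gain in complexity per step (a ring, two C–C bonds and three stereocentres, the trans diester following from the alkene geometry) and a very short approach to A5. On both points it is better than the chosen plan.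
- Against it here: A4 is over-functionalised. The tertiary benzylic hydroxyl at C1 must be removed with control of the C1 configuration (hydride delivery to a benzylic cation next to C2 has no assured facial preference). Both esters must be reduced to methyl groups through alcohol and sulfonate stages, with allyl and benzyl ethers kept apart. The chiral template is stoichiometric and the photochemistry limits scale.
- Comparison: the two plans are equal in taking the absolute configuration from an external chiral controller and in having a stereospecific origin for the C2/C3 relationship. The chosen plan is better after the key step, since no oxygen has to be removed from C1 and no ester has to be reduced, and it sets C1 only once.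

Alternative 3: The cut runs through C4–C4a and C1–C8a, so that ring C is inserted between the carbonyl carbon and the ring B-bearing α-carbon of the cyclobutanone A8. The bromo-iodo arene A9 would be converted at iodine into an arylmagnesium species that adds to the carbonyl of A8 (C4–C4a). A palladium catalyst with a bulky phosphine would then insert into the C–Br bond, the tertiary alkoxide would bind palladium, β-carbon elimination would open the strained C1–C4 bond, and C(sp3)–C(sp2) reductive elimination would close C1–C8a to give A7.
- In its favour: one pot, two bonds and the ring, strain release as driving force, and three contiguous stereocentres carried over from the four-membered ring. After its key step only the C4 ketone must be removed, which is fewer steps than the chosen plan needs to reach the tetralin, a point in its favour.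
- Against it here: enantiopure all-trans A8 is itself a multi-step stereochemical problem. β-Carbon elimination must select C1–C4 over C3–C4. The secondary benzylic alkylpalladium intermediate has a β-hydrogen at C2, so β-hydride elimination competes. The stereochemical course at C1 through the palladium steps is not assured.
- Comparison: alternative 3 is better in ring construction. The two plans are equal in protecting-group logic (ring C benzyl ether, ring B silyl ether). The chosen plan is better in that every stereocentre comes from a commercial reagent through well-understood stereospecific steps.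

Key step: step 6

Remark (design assumption and check of configuration): ring C of 6 and 14 carries hydrogen and not a halogen at the future C8a. A bromide there would serve only a palladium-mediated closure, would be exposed to halogen–lithium exchange in three organolithium operations, and would force C1 to be set by a configurationally labile lithiated benzyl carbamate. Its bromo analogue is kept only as fallback compound F7, and 24, 26 and both sparteine enantiomers are taken as commercial. C3 (R) and C2 (S) of the target correspond to (2S,3R) in 14, and the erythro (7'S,8'R) side chain requires the threo (1S,2S) alcohol 31 before inversion.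

## Steps

Step 1
Reactants: 1 vanillin (4-hydroxy-3-methoxybenzaldehyde)
Product: 2 4-(benzyloxy)-3-methoxybenzaldehyde
Conditions: BnBr, K2CO3, DMF, rt
Reagents that add atoms: benzyl bromide, BrCc1ccccc1
Why: Williamson O-alkylation of the phenoxide; the benzyl ether is the ring C protecting group, inert to organolithium-derived boronate chemistry, acid and fluoride, and removable at the end by hydrogenolysis.

Step 2
Reactants: 2 4-(benzyloxy)-3-methoxybenzaldehyde
Product: 3 [4-(benzyloxy)-3-methoxyphenyl]methanol
Conditions: NaBH4, MeOH/THF, 0 °C
Reagents that add atoms: none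
Why: Chemoselective hydride reduction of the aryl aldehyde to the primary benzylic alcohol.

Step 3
Reactants: 3 [4-(benzyloxy)-3-methoxyphenyl]methanol
Product: 4 1-(benzyloxy)-4-(chloromethyl)-2-methoxybenzene
Conditions: SOCl2, CH2Cl2, 0 °C → rt
Reagents that add atoms: thionyl chloride, O=S(Cl)Cl
Why: Chlorodehydroxylation through the chlorosulfite; the chloride is preferred to the bromide because this electron-rich benzylic halide is then easier to handle yet still undergoes oxidative addition.

Step 4
Reactants: 4 1-(benzyloxy)-4-(chloromethyl)-2-methoxybenzene; 5 bis(pinacolato)diboron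
Product: 6 2-[4-(benzyloxy)-3-methoxybenzyl]-4,4,5,5-tetramethyl-1,3,2-dioxaborolane
Conditions: Pd(dba)2 (cat.), P(4-MeOC6H4)3, KOAc, toluene, 50 °C
Reagents that add atoms: none
Why: Miyaura borylation of a benzylic chloride: oxidative addition of the C–Cl bond to zerovalent palladium, acetate-assisted transmetallation with 5 and reductive elimination; with no aryl halide in the molecule there is no competing site.

Step 5
Reactants: 7 2,4,6-triisopropylbenzoic acid
Product: 8 ethyl 2,4,6-triisopropylbenzoate
Conditions: EtI, K2CO3, DMF, 50 °C
Reagents that add atoms: iodoethane, CCI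
Why: SN2 O-alkylation of the carboxylate avoids attack at the hindered acyl carbon; the bulky aryl ester directs α-lithiation, resists attack by sBuLi and later serves as the leaving group.

Step 6
Reactants: 6 2-[4-(benzyloxy)-3-methoxybenzyl]-4,4,5,5-tetramethyl-1,3,2-dioxaborolane; 8 ethyl 2,4,6-triisopropylbenzoate (two portions)
Product: 14 2-[(2S,3R)-4-(4-benzyloxy-3-methoxyphenyl)-3-methylbutan-2-yl]-4,4,5,5-tetramethyl-1,3,2-dioxaborolane, via (S)-1-lithioethyl 2,4,6-triisopropylbenzoate 9 (not isolated), via lithium boronate complex 10 (not isolated), via (R)-configured monohomologated boronic ester 11 (not isolated), via (R)-1-lithioethyl 2,4,6-triisopropylbenzoate 12 (not isolated), via lithium boronate complex 13 (not isolated)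
Conditions: 8 (1.3 equiv), sBuLi, (−)-sparteine, Et2O, −78 °C; add 6, −78 → 35 °C; cool to −78 °C, transfer into 8 (1.5 equiv), sBuLi, (+)-sparteine, Et2O, −78 → 35 °C
Reagents that add atoms: none
Why: sBuLi/(−)-sparteine removes the pro-S α-hydrogen of 8 to give the configurationally stable carbenoid 9, which adds to the boron atom of 6 with retention to give boronate 10. On warming, the benzyl group migrates from boron to carbon antiperiplanar to the departing triisopropylbenzoate (inversion at the carbenoid carbon), which forms C4–C3 and gives 11 with C3 (R). The cooled mixture is then added to 12, made from 8 with sBuLi/(+)-sparteine; boronate 13 forms, and the secondary alkyl group migrates with retention at C3 and inversion at the new carbenoid carbon, which forms C3–C2 with C2 (S). The closest known reaction type is the iterative, reagent-controlled lithiation–borylation (assembly-line homologation) of boronic esters with enantiomeric α-lithiated hindered benzoates. No ring is closed. Each new stereocentre is controlled only by the sparteine enantiomer through the stereospecific retention/inversion sequence and is independent of the centre already present, so the trans-dimethyl diastereomer follows from the order (S) then (R). The step needs one insertion per stage and attack at boron in preference to deprotonation of the benzylic C–H next to boron; fast boronate formation at −78 °C, the thermal lability of the excess carbenoid (it decomposes before migration releases a new boronic ester) and the absence of any halogen or acidic group in 6 should secure this. A mismatched insertion ends as a separable diastereomer and not as loss of enantiomeric purity of 14.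

Step 7
Reactants: 1 vanillin
Product: 15 3-methoxy-4-(triisopropylsilyloxy)benzaldehyde
Conditions: iPr3SiCl, imidazole, DMF, rt
Reagents that add atoms: chlorotriisopropylsilane, CC(C)[Si](Cl)(C(C)C)C(C)C
Why: Silylation of the phenol; the bulky aryl silyl ether withstands sBuLi at −78 °C and CF3CO2H and is removable with fluoride without touching the ring C benzyl ether.

Step 8
Reactants: 15 3-methoxy-4-(triisopropylsilyloxy)benzaldehyde
Product: 16 [3-methoxy-4-(triisopropylsilyloxy)phenyl]methanol
Conditions: NaBH4, MeOH/THF, 0 °C
Reagents that add atoms: none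
Why: Hydride reduction of the aldehyde; the hindered aryl silyl ether should survive the brief, cold, weakly basic conditions.

Step 9
Reactants: 16 [3-methoxy-4-(triisopropylsilyloxy)phenyl]methanol
Product: 17 3-methoxy-4-(triisopropylsilyloxy)benzyl N,N-diisopropylcarbamate
Conditions: iPr2NCOCl, Et3N, DMAP (cat.), CH2Cl2, reflux
Reagents that add atoms: N,N-diisopropylcarbamoyl chloride, CC(C)N(C(C)C)C(Cl)=O
Why: O-carbamoylation of the primary alcohol; the hindered carbamate directs benzylic lithiation and is the leaving group of the subsequent 1,2-migration.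

Step 10
Reactants: 14 2-[(2S,3R)-4-(4-benzyloxy-3-methoxyphenyl)-3-methylbutan-2-yl]-4,4,5,5-tetramethyl-1,3,2-dioxaborolane; 17 3-methoxy-4-(triisopropylsilyloxy)benzyl N,N-diisopropylcarbamate
Product: 21 (1RS,2S,3R)-4-[4-(benzyloxy)-3-methoxyphenyl]-1-[3-methoxy-4-(triisopropylsilyloxy)phenyl]-2,3-dimethylbutan-1-ol (both C1 epimers), via α-lithiated carbamate 18 (not isolated), via lithium boronate complex 19 (not isolated), via secondary benzylic boronic ester 20 (not isolated)
Conditions: 17 (1.3 equiv), sBuLi, TMEDA, Et2O, −78 °C; add 14, −78 °C → rt (MgBr2·OEt2, MeOH); then NaBO3·4H2O, THF/H2O, rt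
Reagents that add atoms: sodium perborate tetrahydrate (supplies the hydroxyl oxygen), [Na+].[Na+].O[B-]1(O)OO[B-](O)(O)OO1
Why: Lithiation–borylation–oxidation of a primary benzylic carbamate: carbamate-directed benzylic lithiation gives 18, which adds to the boron of 14; the secondary alkyl group then migrates with retention at C2 and expels the carbamate (C1–C2 formed), and mild perborate oxidation of the C–B bond gives the alcohol. No chiral ligand is used because the configuration at C1 is erased in step 11. C2 and C3 are not touched.

Step 11
Reactants: 21 (1RS,2S,3R)-4-[4-(benzyloxy)-3-methoxyphenyl]-1-[3-methoxy-4-(triisopropylsilyloxy)phenyl]-2,3-dimethylbutan-1-ol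
Product: 22 (1S,2S,3R)-7-(benzyloxy)-6-methoxy-1-[3-methoxy-4-(triisopropylsilyloxy)phenyl]-2,3-dimethyl-1,2,3,4-tetrahydronaphthalene
Conditions: CF3CO2H, CH2Cl2, −20 → 0 °C
Reagents that add atoms: none
Why: Acid ionises either C1 epimer to the same benzylic cation, stabilised by the para silyloxy group of ring B, and intramolecular Friedel–Crafts alkylation through C8a (para to the C6 methoxy group) closes the six-membered ring. A chair-like transition state with the C2 and C3 methyl groups and ring B all pseudo-equatorial should give the all-trans tetralin, so C1 (S) is set by substrate control from C2 and both epimers converge.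

Step 12
Reactants: 22 (1S,2S,3R)-7-(benzyloxy)-6-methoxy-1-[3-methoxy-4-(triisopropylsilyloxy)phenyl]-2,3-dimethyl-1,2,3,4-tetrahydronaphthalene
Product: 23 4-[(1S,2S,3R)-7-(benzyloxy)-6-methoxy-2,3-dimethyl-1,2,3,4-tetrahydronaphthalen-1-yl]-2-methoxyphenol
Conditions: Bu4NF, THF, 0 °C
Reagents that add atoms: none
Why: Fluoride cleaves the aryl Si–O bond and leaves the benzyl ether untouched, so the ring B phenol becomes the only free hydroxyl of the tetralin.

Step 13
Reactants: 24 4-bromo-2-methoxyphenol
Product: 25 (4-bromo-2-methoxyphenoxy)(tert-butyl)dimethylsilane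
Conditions: tBuMe2SiCl, imidazole, DMF, rt
Reagents that add atoms: tert-butylchlorodimethylsilane, CC(C)(C)[Si](C)(C)Cl
Why: Phenol silylation; the ring A protecting group is chosen to survive the later hydrogenolysis of the C8' benzyl ether and to leave together with the C7' silyl ether.

Step 14
Reactants: 26 ethyl (S)-2-(benzyloxy)propanoate
Product: 27 (S)-2-(benzyloxy)propanal
Conditions: iBu2AlH, CH2Cl2, −78 °C; aq. potassium sodium tartrate
Reagents that add atoms: none
Why: Partial reduction of the ester through the stable tetrahedral aluminium hemiacetal at −78 °C; the aldehyde is used at once, without chromatography, to avoid racemisation.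

Step 15
Reactants: 25 (4-bromo-2-methoxyphenoxy)(tert-butyl)dimethylsilane; 27 (S)-2-(benzyloxy)propanal
Product: 29 (1S,2S)-2-(benzyloxy)-1-[4-(tert-butyldimethylsilyloxy)-3-methoxyphenyl]propan-1-ol, via arylmagnesium bromide 28 (not isolated)
Conditions: 25, Mg, Et2O, reflux; then 27, MgBr2·OEt2, CH2Cl2, −78 °C
Reagents that add atoms: none
Why: Cram-chelate Grignard addition: magnesium bridges the aldehyde and the α-benzyloxy oxygen, and the aryl group adds to the face opposite the C8' methyl group, which should give the syn (threo, 1S,2S) alcohol; a minor anti isomer is removable by chromatography. C7' is set here by substrate control from the lactate-derived centre.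

Step 16
Reactants: 29 (1S,2S)-2-(benzyloxy)-1-[4-(tert-butyldimethylsilyloxy)-3-methoxyphenyl]propan-1-ol
Product: 30 tert-butyl{(1S,2S)-2-(benzyloxy)-1-[4-(tert-butyldimethylsilyloxy)-3-methoxyphenyl]propoxy}dimethylsilane
Conditions: tBuMe2SiOTf, 2,6-lutidine, CH2Cl2, −78 → 0 °C
Reagents that add atoms: tert-butyldimethylsilyl trifluoromethanesulfonate, CC(C)(C)[Si](C)(C)OS(=O)(=O)C(F)(F)F
Why: Silylation of the hindered benzylic alcohol with the silyl triflate under non-ionising basic conditions, so that C7' is not epimerised.

Step 17
Reactants: 30 tert-butyl{(1S,2S)-2-(benzyloxy)-1-[4-(tert-butyldimethylsilyloxy)-3-methoxyphenyl]propoxy}dimethylsilane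
Product: 31 (1S,2S)-1-(tert-butyldimethylsilyloxy)-1-[4-(tert-butyldimethylsilyloxy)-3-methoxyphenyl]propan-2-ol
Conditions: H2 (1 atm), Pd/C, EtOAc, rt
Reagents that add atoms: none
Why: Hydrogenolysis of the alkyl benzyl ether; in EtOAc the silyl ethers and the hindered, silylated benzylic C–O bond should remain, so the free hydroxyl ends up at C8' by construction.

Step 18
Reactants: 23 4-[(1S,2S,3R)-7-(benzyloxy)-6-methoxy-2,3-dimethyl-1,2,3,4-tetrahydronaphthalen-1-yl]-2-methoxyphenol; 31 (1S,2S)-1-(tert-butyldimethylsilyloxy)-1-[4-(tert-butyldimethylsilyloxy)-3-methoxyphenyl]propan-2-ol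
Product: 32 erythro (7'S,8'R) aryl ether: ring B oxygen of the tetralin bonded to C8' of the side chain; ring C benzyl ether; ring A and C7' tert-butyldimethylsilyl ethers
Conditions: PPh3, DIAD, THF, 0 °C → rt
Reagents that add atoms: none
Why: Mitsunobu etherification: the alkoxyphosphonium ion of 31 is displaced by the phenoxide of 23 in an SN2 reaction with inversion at C8', which turns the threo (1S,2S) alcohol into the erythro (7'S,8'R) aryl ether. 23 offers only one acidic hydroxyl.

Step 19
Reactants: 32 erythro bis-silyl ether
Product: 33 (1S,2R)-2-{4-[(1S,2S,3R)-7-(benzyloxy)-6-methoxy-2,3-dimethyl-1,2,3,4-tetrahydronaphthalen-1-yl]-2-methoxyphenoxy}-1-(4-hydroxy-3-methoxyphenyl)propan-1-ol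
Conditions: Bu4NF, AcOH, THF, 0 °C → rt
Reagents that add atoms: none
Why: Fluoride removes the aryl and the benzylic silyl ether; acetic acid buffering should keep the liberated para-hydroxybenzyl alcohol from base-induced quinone methide formation, so C7' is not epimerised.

Step 20
Reactants: 33 ring C benzyl ether of the target
Product: 34 (1S,2R)-1-(4-hydroxy-3-methoxyphenyl)-2-{4-[(1S,2S,3R)-7-hydroxy-6-methoxy-2,3-dimethyl-1,2,3,4-tetrahydronaphthalen-1-yl]-2-methoxyphenoxy}propan-1-ol (CID53359464)
Conditions: H2 (1 atm), Pd/C, EtOAc, rt
Reagents that add atoms: none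
Why: Hydrogenolysis of the remaining aryl benzyl ether under neutral conditions; the benzylic C7' hydroxyl, the homobenzylic C8'–O ether and the doubly benzylic C1–H are not expected to be reduced at atmospheric pressure in EtOAc.

## Compound list

1 | vanillin (4-hydroxy-3-methoxybenzaldehyde) | COc1cc(C=O)ccc1O | starting material
2 | 4-(benzyloxy)-3-methoxybenzaldehyde | COc1cc(C=O)ccc1OCc1ccccc1 | intermediate
3 | [4-(benzyloxy)-3-methoxyphenyl]methanol | COc1cc(CO)ccc1OCc1ccccc1 | intermediate
4 | 1-(benzyloxy)-4-(chloromethyl)-2-methoxybenzene | COc1cc(CCl)ccc1OCc1ccccc1 | intermediate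
5 | bis(pinacolato)diboron | CC1(C)OB(B2OC(C)(C)C(C)(C)O2)OC1(C)C | starting material
6 | 2-[4-(benzyloxy)-3-methoxybenzyl]-4,4,5,5-tetramethyl-1,3,2-dioxaborolane | COc1cc(CB2OC(C)(C)C(C)(C)O2)ccc1OCc1ccccc1 | intermediate
7 | 2,4,6-triisopropylbenzoic acid | CC(C)c1cc(C(C)C)c(C(=O)O)c(C(C)C)c1 | starting material
8 | ethyl 2,4,6-triisopropylbenzoate | CCOC(=O)c1c(C(C)C)cc(C(C)C)cc1C(C)C | intermediate
9 | (S)-1-lithioethyl 2,4,6-triisopropylbenzoate (sparteine ligand omitted) | C[C@H]([Li])OC(=O)c1c(C(C)C)cc(C(C)C)cc1C(C)C | intermediate
10 | lithium boronate complex of 6 and 9 (carbenoid carbon S) | C[C@H]([B-]1(Cc2ccc(OCc3ccccc3)c(OC)c2)OC(C)(C)C(C)(C)O1)OC(=O)c1c(C(C)C)cc(C(C)C)cc1C(C)C.[Li+] | intermediate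
11 | (R)-2-[1-(4-benzyloxy-3-methoxyphenyl)propan-2-yl]-4,4,5,5-tetramethyl-1,3,2-dioxaborolane | COc1cc(C[C@@H](C)B2OC(C)(C)C(C)(C)O2)ccc1OCc1ccccc1 | intermediate
12 | (R)-1-lithioethyl 2,4,6-triisopropylbenzoate (sparteine ligand omitted) | C[C@@H]([Li])OC(=O)c1c(C(C)C)cc(C(C)C)cc1C(C)C | intermediate
13 | lithium boronate complex of 11 and 12 (carbenoid carbon R) | C[C@@H]([B-]1([C@H](C)Cc2ccc(OCc3ccccc3)c(OC)c2)OC(C)(C)C(C)(C)O1)OC(=O)c1c(C(C)C)cc(C(C)C)cc1C(C)C.[Li+] | intermediate
14 | 2-[(2S,3R)-4-(4-benzyloxy-3-methoxyphenyl)-3-methylbutan-2-yl]-4,4,5,5-tetramethyl-1,3,2-dioxaborolane | COc1cc(C[C@@H](C)[C@H](C)B2OC(C)(C)C(C)(C)O2)ccc1OCc1ccccc1 | intermediate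
15 | 3-methoxy-4-(triisopropylsilyloxy)benzaldehyde | COc1cc(C=O)ccc1O[Si](C(C)C)(C(C)C)C(C)C | intermediate
16 | [3-methoxy-4-(triisopropylsilyloxy)phenyl]methanol | COc1cc(CO)ccc1O[Si](C(C)C)(C(C)C)C(C)C | intermediate
17 | 3-methoxy-4-(triisopropylsilyloxy)benzyl N,N-diisopropylcarbamate | COc1cc(COC(=O)N(C(C)C)C(C)C)ccc1O[Si](C(C)C)(C(C)C)C(C)C | intermediate
18 | α-lithiated carbamate of 17 (TMEDA ligand omitted; racemic) | COc1cc(C([Li])OC(=O)N(C(C)C)C(C)C)ccc1O[Si](C(C)C)(C(C)C)C(C)C | intermediate
19 | lithium boronate complex of 14 and 18 (both configurations at the benzylic carbon) | COc1cc(C(OC(=O)N(C(C)C)C(C)C)[B-]2([C@@H](C)[C@H](C)Cc3ccc(OCc4ccccc4)c(OC)c3)OC(C)(C)C(C)(C)O2)ccc1O[Si](C(C)C)(C(C)C)C(C)C.[Li+] | intermediate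
20 | secondary benzylic pinacol boronic ester: boron on C1 (both epimers), C2 and C3 configured as in 14 | COc1cc(C(B2OC(C)(C)C(C)(C)O2)[C@@H](C)[C@H](C)Cc2ccc(OCc3ccccc3)c(OC)c2)ccc1O[Si](C(C)C)(C(C)C)C(C)C | intermediate
21 | (1RS,2S,3R)-4-[4-(benzyloxy)-3-methoxyphenyl]-1-[3-methoxy-4-(triisopropylsilyloxy)phenyl]-2,3-dimethylbutan-1-ol | COc1cc(C(O)[C@@H](C)[C@H](C)Cc2ccc(OCc3ccccc3)c(OC)c2)ccc1O[Si](C(C)C)(C(C)C)C(C)C | intermediate
22 | (1S,2S,3R)-7-(benzyloxy)-6-methoxy-1-[3-methoxy-4-(triisopropylsilyloxy)phenyl]-2,3-dimethyl-1,2,3,4-tetrahydronaphthalene | COc1cc([C@H]2c3cc(OCc4ccccc4)c(OC)cc3C[C@@H](C)[C@@H]2C)ccc1O[Si](C(C)C)(C(C)C)C(C)C | intermediate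
23 | 4-[(1S,2S,3R)-7-(benzyloxy)-6-methoxy-2,3-dimethyl-1,2,3,4-tetrahydronaphthalen-1-yl]-2-methoxyphenol | COc1cc([C@H]2c3cc(OCc4ccccc4)c(OC)cc3C[C@@H](C)[C@@H]2C)ccc1O | intermediate
24 | 4-bromo-2-methoxyphenol | COc1cc(Br)ccc1O | starting material
25 | (4-bromo-2-methoxyphenoxy)(tert-butyl)dimethylsilane | COc1cc(Br)ccc1O[Si](C)(C)C(C)(C)C | intermediate
26 | ethyl (S)-2-(benzyloxy)propanoate | CCOC(=O)[C@H](C)OCc1ccccc1 | starting material
27 | (S)-2-(benzyloxy)propanal | O=C[C@H](C)OCc1ccccc1 | intermediate
28 | [4-(tert-butyldimethylsilyloxy)-3-methoxyphenyl]magnesium bromide | COc1cc([Mg]Br)ccc1O[Si](C)(C)C(C)(C)C | intermediate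
29 | (1S,2S)-2-(benzyloxy)-1-[4-(tert-butyldimethylsilyloxy)-3-methoxyphenyl]propan-1-ol | COc1cc([C@H](O)[C@H](C)OCc2ccccc2)ccc1O[Si](C)(C)C(C)(C)C | intermediate
30 | tert-butyl{(1S,2S)-2-(benzyloxy)-1-[4-(tert-butyldimethylsilyloxy)-3-methoxyphenyl]propoxy}dimethylsilane | COc1cc([C@H](O[Si](C)(C)C(C)(C)C)[C@H](C)OCc2ccccc2)ccc1O[Si](C)(C)C(C)(C)C | intermediate
31 | (1S,2S)-1-(tert-butyldimethylsilyloxy)-1-[4-(tert-butyldimethylsilyloxy)-3-methoxyphenyl]propan-2-ol | COc1cc([C@H](O[Si](C)(C)C(C)(C)C)[C@H](C)O)ccc1O[Si](C)(C)C(C)(C)C | intermediate
32 | erythro (7'S,8'R) aryl ether of 23 and 31: ring C benzyl ether, ring A and C7' tert-butyldimethylsilyl ethers | COc1cc([C@H](O[Si](C)(C)C(C)(C)C)[C@@H](C)Oc2ccc([C@H]3c4cc(OCc5ccccc5)c(OC)cc4C[C@@H](C)[C@@H]3C)cc2OC)ccc1O[Si](C)(C)C(C)(C)C | intermediate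
33 | (1S,2R)-2-{4-[(1S,2S,3R)-7-(benzyloxy)-6-methoxy-2,3-dimethyl-1,2,3,4-tetrahydronaphthalen-1-yl]-2-methoxyphenoxy}-1-(4-hydroxy-3-methoxyphenyl)propan-1-ol | COc1cc([C@H](O)[C@@H](C)Oc2ccc([C@H]3c4cc(OCc5ccccc5)c(OC)cc4C[C@@H](C)[C@@H]3C)cc2OC)ccc1O | intermediate
34 | (1S,2R)-1-(4-hydroxy-3-methoxyphenyl)-2-{4-[(1S,2S,3R)-7-hydroxy-6-methoxy-2,3-dimethyl-1,2,3,4-tetrahydronaphthalen-1-yl]-2-methoxyphenoxy}propan-1-ol (CID53359464) | COc1cc([C@H](O)[C@@H](C)Oc2ccc([C@H]3c4cc(O)c(OC)cc4C[C@@H](C)[C@@H]3C)cc2OC)ccc1O | target

## Step count and least certain steps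

Total: 20 steps. Longest linear sequence: 11 steps (steps 1, 2, 3, 4, 6, 10, 11, 12, 18, 19, 20, from 1 to 34).

**Step 6 (key step).** The most likely failure is erosion of diastereomeric purity, because each diamine-mediated deprotonation is highly but not perfectly enantioselective. A second risk is a double insertion of the first carbenoid if its excess is not destroyed before the migration releases 11. Both arise from generating the reagents in the flask. Fallback, setting out from 6 and 8: the two carbenoids are prepared as isolable tin compounds. 8 is deprotonated with sBuLi and (−)- or (+)-sparteine and quenched with Me3SnCl to give (S)-1-(trimethylstannyl)ethyl 2,4,6-triisopropylbenzoate F1 and (R)-1-(trimethylstannyl)ethyl 2,4,6-triisopropylbenzoate F2, each recrystallised to enantiomeric purity. Tin–lithium exchange with nBuLi (Et2O, −78 °C) regenerates 9 from F1 and 12 from F2 in exact stoichiometry. 6 is homologated with 9 from F1, 11 is isolated and purified, and 11 is then homologated with 12 from F2; the route is rejoined at 14.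

**Step 10.** The most likely failure is slow or reversible boronate formation at the hindered, α- and β-branched boron centre of 14, so that 18 decomposes before it is captured. Partial loss of the aryl silyl ether in the oxidative work-up is a second risk. Fallback, setting out from 14: Matteson homologation with LiCHCl2 (from CH2Cl2 and nBuLi, THF, −100 °C, then ZnCl2) gives 2-[(1RS,2S,3R)-4-(4-benzyloxy-3-methoxyphenyl)-1-chloro-2,3-dimethylbutyl]-4,4,5,5-tetramethyl-1,3,2-dioxaborolane F3, and buffered perborate oxidation gives (2S,3R)-4-[4-(benzyloxy)-3-methoxyphenyl]-2,3-dimethylbutanal F4. Separately, 24 is silylated to (4-bromo-2-methoxyphenoxy)triisopropylsilane F5 and converted with Mg into [3-methoxy-4-(triisopropylsilyloxy)phenyl]magnesium bromide F6. Addition of F6 to F4 at −78 °C gives 21, in which both C1 epimers are acceptable, and the route is rejoined there.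

**Step 11.** The most likely failure is insufficient facial selectivity at C1 (formation of the 1,2-cis epimer), or closure through the position ortho to the methoxy group, because the outcome rests on conformational preference alone. Fallback, setting out from 14, with reagent control at C1 and a stereoretentive ring closure: N-bromosuccinimide (MeCN, 0 °C) brominates ring C para to the methoxy group to give 2-[(2S,3R)-4-(4-benzyloxy-2-bromo-5-methoxyphenyl)-3-methylbutan-2-yl]-4,4,5,5-tetramethyl-1,3,2-dioxaborolane F7. 17 is lithiated with sBuLi in the presence of a chiral bis(oxazoline) or sparteine ligand chosen to enrich the (S)-configured form of 18 by dynamic resolution, and reaction with F7 gives the (S)-configured secondary benzylic boronic ester F8 (boron on C1, bromine on C8a). Pd(PPh3)4/Ag2O (DME, 85 °C) then effects an intramolecular Suzuki–Miyaura coupling with retention at C1 to give 22, where the route is rejoined. This path is longer, depends on the configurationally labile carbenoid and exposes an aryl bromide to an organolithium reagent, which is why it is not the first choice.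

**Step 18.** The most likely failure is slow SN2 displacement at the secondary carbinol next to the bulky silyloxybenzyl group. This would give room to elimination, to silyl migration between the vicinal oxygens, or to participation of the electron-rich ring A with erosion of the inversion. Fallback, setting out from 23: Mitsunobu reaction with ethyl (S)-lactate, an unhindered and activated alcohol, gives ethyl (R)-2-{4-[(1S,2S,3R)-7-(benzyloxy)-6-methoxy-2,3-dimethyl-1,2,3,4-tetrahydronaphthalen-1-yl]-2-methoxyphenoxy}propanoate F9. iBu2AlH (CH2Cl2, −78 °C) gives the (R)-2-aryloxypropanal F10. The Grignard reagent 28, transmetallated with ClTi(OiPr)3 to exclude chelation, adds under Felkin–Anh control to give the erythro (7'S,8'R) alcohol F11, which still carries the ring A silyl ether. Bu4NF/AcOH then gives 33, where the route is rejoined.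

**Step 15.** The most likely failure is incomplete chelation control, giving a mixture of threo and erythro alcohols, together with partial racemisation of the α-alkoxy aldehyde 27 before the addition. Fallback, setting out from 26: MeNHOMe·HCl/iPrMgCl converts the ester into (S)-2-(benzyloxy)-N-methoxy-N-methylpropanamide F12. Addition of 28 gives (S)-2-(benzyloxy)-1-[4-(tert-butyldimethylsilyloxy)-3-methoxyphenyl]propan-1-one F13. Corey–Bakshi–Shibata reduction with the (S)-2-methyl-oxazaborolidine and BH3·SMe2, in which the catalyst and not the α-stereocentre chooses the carbonyl face, then gives 29, where the route is rejoined.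

## Further compounds

F1 | step 6 | (S)-1-(trimethylstannyl)ethyl 2,4,6-triisopropylbenzoate | C[C@H]([Sn](C)(C)C)OC(=O)c1c(C(C)C)cc(C(C)C)cc1C(C)C
F2 | step 6 | (R)-1-(trimethylstannyl)ethyl 2,4,6-triisopropylbenzoate | C[C@@H]([Sn](C)(C)C)OC(=O)c1c(C(C)C)cc(C(C)C)cc1C(C)C
F3 | step 10 | 2-[(1RS,2S,3R)-4-(4-benzyloxy-3-methoxyphenyl)-1-chloro-2,3-dimethylbutyl]-4,4,5,5-tetramethyl-1,3,2-dioxaborolane | COc1cc(C[C@@H](C)[C@H](C)C(Cl)B2OC(C)(C)C(C)(C)O2)ccc1OCc1ccccc1
F4 | step 10 | (2S,3R)-4-[4-(benzyloxy)-3-methoxyphenyl]-2,3-dimethylbutanal | COc1cc(C[C@@H](C)[C@H](C)C=O)ccc1OCc1ccccc1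
F5 | step 10 | (4-bromo-2-methoxyphenoxy)triisopropylsilane | COc1cc(Br)ccc1O[Si](C(C)C)(C(C)C)C(C)C
F6 | step 10 | [3-methoxy-4-(triisopropylsilyloxy)phenyl]magnesium bromide | COc1cc([Mg]Br)ccc1O[Si](C(C)C)(C(C)C)C(C)C
F7 | step 11 | 2-[(2S,3R)-4-(4-benzyloxy-2-bromo-5-methoxyphenyl)-3-methylbutan-2-yl]-4,4,5,5-tetramethyl-1,3,2-dioxaborolane | COc1cc(C[C@@H](C)[C@H](C)B2OC(C)(C)C(C)(C)O2)c(Br)cc1OCc1ccccc1
F8 | step 11 | secondary benzylic pinacol boronic ester with (S)-configured boron-bearing C1, C2 and C3 as in 14, bromine on C8a, ring B triisopropylsilyl ether, ring C benzyl ether | COc1cc([C@@H](B2OC(C)(C)C(C)(C)O2)[C@@H](C)[C@H](C)Cc2cc(OC)c(OCc3ccccc3)cc2Br)ccc1O[Si](C(C)C)(C(C)C)C(C)C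
F9 | step 18 | ethyl (R)-2-{4-[(1S,2S,3R)-7-(benzyloxy)-6-methoxy-2,3-dimethyl-1,2,3,4-tetrahydronaphthalen-1-yl]-2-methoxyphenoxy}propanoate | CCOC(=O)[C@@H](C)Oc1ccc([C@H]2c3cc(OCc4ccccc4)c(OC)cc3C[C@@H](C)[C@@H]2C)cc1OC
F10 | step 18 | (R)-2-{4-[(1S,2S,3R)-7-(benzyloxy)-6-methoxy-2,3-dimethyl-1,2,3,4-tetrahydronaphthalen-1-yl]-2-methoxyphenoxy}propanal | O=C[C@@H](C)Oc1ccc([C@H]2c3cc(OCc4ccccc4)c(OC)cc3C[C@@H](C)[C@@H]2C)cc1OC
F11 | step 18 | (1S,2R)-2-{4-[(1S,2S,3R)-7-(benzyloxy)-6-methoxy-2,3-dimethyl-1,2,3,4-tetrahydronaphthalen-1-yl]-2-methoxyphenoxy}-1-[4-(tert-butyldimethylsilyloxy)-3-methoxyphenyl]propan-1-ol | COc1cc([C@H](O)[C@@H](C)Oc2ccc([C@H]3c4cc(OCc5ccccc5)c(OC)cc4C[C@@H](C)[C@@H]3C)cc2OC)ccc1O[Si](C)(C)C(C)(C)C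
F12 | step 15 | (S)-2-(benzyloxy)-N-methoxy-N-methylpropanamide | CON(C)C(=O)[C@H](C)OCc1ccccc1
F13 | step 15 | (S)-2-(benzyloxy)-1-[4-(tert-butyldimethylsilyloxy)-3-methoxyphenyl]propan-1-one | COc1cc(C(=O)[C@H](C)OCc2ccccc2)ccc1O[Si](C)(C)C(C)(C)C
A1 | alternative 1 | all-trans 7-hydroxy-6-methoxy-1-(3-methoxy-4-pivaloyloxyphenyl)-2-methyltetralin-3-carbaldehyde | CC(C)(C)C(=O)Oc1ccc([C@H]2c3cc(O)c(OC)cc3C[C@@H](C=O)[C@@H]2C)cc1OC
A2 | alternative 1 | 4-(3-hydroxy-4-methoxyphenyl)-4-(3-methoxy-4-pivaloyloxyphenyl)-3-methylbutanal with C1 and C2 configured as in the target | CC(C)(C)C(=O)Oc1ccc([C@@H](c2ccc(OC)c(O)c2)[C@@H](C)CC=O)cc1OC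
A3 | alternative 1 | formaldehyde | C=O
A4 | alternative 2 | dimethyl 1-(4-allyloxy-3-methoxyphenyl)-7-benzyloxy-1-hydroxy-6-methoxytetralin-2,3-dicarboxylate (esters trans, hydroxyl cis to the C2 ester) | C=CCOc1ccc([C@@]2(O)c3cc(OCc4ccccc4)c(OC)cc3C[C@@H](C(=O)OC)[C@@H]2C(=O)OC)cc1OC
A5 | alternative 2 | (4-allyloxy-3-methoxyphenyl)(5-benzyloxy-4-methoxy-2-methylphenyl)methanone | C=CCOc1ccc(C(=O)c2cc(OCc3ccccc3)c(OC)cc2C)cc1OC
A6 | alternative 2 | dimethyl fumarate | COC(=O)/C=C/C(=O)OC
A7 | alternative 3 | all-trans 6-benzyloxy-7-methoxy-2,3-dimethyl-4-[3-methoxy-4-(triisopropylsilyloxy)phenyl]-1-tetralone (ketone at target C4) | COc1cc([C@H]2c3cc(OCc4ccccc4)c(OC)cc3C(=O)[C@@H](C)[C@@H]2C)ccc1O[Si](C(C)C)(C(C)C)C(C)C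
A8 | alternative 3 | all-trans 2-[3-methoxy-4-(triisopropylsilyloxy)phenyl]-3,4-dimethylcyclobutan-1-one | COc1cc([C@H]2C(=O)[C@@H](C)[C@@H]2C)ccc1O[Si](C(C)C)(C(C)C)C(C)C
A9 | alternative 3 | 1-(benzyloxy)-5-bromo-4-iodo-2-methoxybenzene | COc1cc(I)c(Br)cc1OCc1ccccc1
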